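**Strategy.** The quinone ring is opened between C3 (bearing the docosyl chain) and C2 (bearing OH). The unit C2(OH)=C3–C4(=O) of the six-membered ring is an enolised 1,3-diketone, so C2 sits at the carboxyl oxidation level and the target is simply the enol form of a Dieckmann product. An intramolecular Claisen condensation of the acyclic keto ester methyl (3E)-4-methoxy-2,5-dioxooctacos-3-enoate therefore closes the ring and delivers the hydroxyquinone in one operation, without redox adjustment or protecting groups. The cis-enedione geometry and the vinylic OMe of this precursor are set by oxidative dearomatisation of a 3-methoxyfuran built from lignoceric acid and lithiated methoxyallene.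

Key step: step 6

Remark: the target has no stereocentre; the only stereochemical element on the route is the C3=C4 geometry of 11. Ring numbering of the target: C1 (C=O next to CH), C2 (C–OH), C3 (C–docosyl), C4 (C=O), C5 (C–OMe), C6 (CH). Chain atoms C1, C2, C3, C4, C5, C6 of 11 become ring atoms C2, C1, C6, C5, C4, C3.

**Step 1**
Reactants: 1 tetracosanoic acid (lignoceric acid)
Product: 3 N-methoxy-N-methyltetracosanamide, via acyl imidazole 2 (not isolated)
Conditions: CDI, THF, 45 °C; then MeNH(OMe)·HCl, 45 °C → rt
Reagents that add atoms: N,O-dimethylhydroxylamine hydrochloride, CNOC.Cl; 1,1'-carbonyldiimidazole, O=C(n1ccnc1)n1ccnc1 (imidazolyl group in intermediate 2 only)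
Why: Activation of the acid as its acyl imidazole followed by aminolysis is the standard Weinreb amide synthesis, and warm THF should keep the C24 chain in solution.

**Step 2**
Reactants: 3 N-methoxy-N-methyltetracosanamide; 4 methoxyallene (1-methoxypropa-1,2-diene)
Product: 6 3-methoxyheptacosa-1,2-dien-4-one, via 1-lithio-1-methoxyallene 5 (not isolated)
Conditions: 4 (1.6 equiv), n-BuLi (1.5 equiv), THF, −40 °C; then 3 in THF, −40 → −20 °C; aq. NH4Cl
Reagents that add atoms: n-butyllithium, [Li]CCCC (lithium of intermediate 5 only)
Why: n-BuLi deprotonates methoxyallene at C1 and the alkoxyallenyllithium should add once to the amide, the chelated tetrahedral adduct preventing over-addition (Weinreb ketone synthesis) and releasing the 1-methoxyallenyl ketone on quench.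

**Step 3**
Reactants: 6 3-methoxyheptacosa-1,2-dien-4-one
Product: 7 3-methoxy-2-tricosylfuran
Conditions: AgNO3 (10 mol%), acetone–CH2Cl2, rt, dark
Reagents that add atoms: none
Why: In this Ag(I)-catalysed allenyl ketone cycloisomerisation the carbonyl oxygen should attack the silver-activated terminal allene carbon (5-endo) and protodemetallation with aromatisation gives the furan, silver being chosen because Pd catalysts tend to dimerise terminal allenyl ketones.

**Step 4**
Reactants: 7 3-methoxy-2-tricosylfuran; 8 methyl chloroformate
Product: 10 methyl 4-methoxy-5-tricosylfuran-2-carboxylate, via furyllithium 9 (not isolated)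
Conditions: n-BuLi, THF, −20 → 0 °C; then cannulated into ClCO2Me (3 equiv), THF, −78 °C
Reagents that add atoms: n-butyllithium, [Li]CCCC (lithium of intermediate 9 only)
Why: Furans are deprotonated at the free α-position (C5, next to the ring oxygen) much faster than at C4 or in the side chain, and inverse addition to excess chloroformate should give the ester without ketone formation (α-lithiation/acylation).

**Step 5**
Reactants: 10 methyl 4-methoxy-5-tricosylfuran-2-carboxylate
Product: 11 methyl (3E)-4-methoxy-2,5-dioxooctacos-3-enoate (the two ketone carbons cis across C3=C4)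
Conditions: DMDO (1.1 equiv), acetone–CH2Cl2, −20 → 0 °C; evaporated and used crude
Reagents that add atoms: dimethyldioxirane, CC1(C)OO1
Why: DMDO should epoxidise the most electron-rich furan bond (C4=C5, carrying OMe and alkyl) and the epoxide collapses with ring opening to the enedione, whose acyl groups are necessarily cis (oxidative furan ring opening); neutral anhydrous conditions protect the labile product.

**Step 6**
Reactants: 11 methyl (3E)-4-methoxy-2,5-dioxooctacos-3-enoate
Product: 13 3-docosyl-2-hydroxy-5-methoxycyclohexa-2,5-diene-1,4-dione, via potassium quinonolate 12 (not isolated)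
Conditions: t-BuOK (1.5 equiv), THF, 0 °C → rt; then 1 M HCl, 0 °C
Reagents that add atoms: potassium tert-butoxide, CC(C)(C)[O-].[K+] (potassium of intermediate 12 only)
Why: t-BuOK removes a proton from C6 of 11, the only enolisable position, and the enolate carbon adds to the ester carbonyl C1; loss of methoxide gives the cyclohexenetrione, which tautomerises and is deprotonated to quinonolate 12, and acid liberates 13. The closest known reaction type is the Dieckmann (intramolecular Claisen) cyclisation of 5-oxo esters to cyclohexane-1,3-diones. The six-membered ring closes in a 6-(enolexo)-exo-trig mode. No stereocentre is formed. The step needs C-acylation at the ester in preference to 5-exo aldol addition at the C2 ketone; this should be secured because that ketone is a vinylogous ester carbonyl deactivated by the 4-OMe group, because the aldolate can revert, and because only the Claisen pathway ends in the irreversibly formed, strongly stabilised quinonolate. The cis placement of the two acyl arms across C3=C4, required for closure, is fixed by the furan origin of 11.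

**Compound list**
1 | tetracosanoic acid (lignoceric acid) | CCCCCCCCCCCCCCCCCCCCCCCC(=O)O | starting material
2 | 1-(1H-imidazol-1-yl)tetracosan-1-one (acyl imidazole) | CCCCCCCCCCCCCCCCCCCCCCCC(=O)n1ccnc1 | intermediate (not isolated)
3 | N-methoxy-N-methyltetracosanamide | CCCCCCCCCCCCCCCCCCCCCCCC(=O)N(C)OC | intermediate
4 | methoxyallene (1-methoxypropa-1,2-diene) | COC=C=C | starting material
5 | 1-lithio-1-methoxyallene | [Li]C(OC)=C=C | intermediate (not isolated)
6 | 3-methoxyheptacosa-1,2-dien-4-one | C=C=C(OC)C(=O)CCCCCCCCCCCCCCCCCCCCCCC | intermediate
7 | 3-methoxy-2-tricosylfuran | COc1ccoc1CCCCCCCCCCCCCCCCCCCCCCC | intermediate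
8 | methyl chloroformate | COC(=O)Cl | starting material
9 | (4-methoxy-5-tricosylfuran-2-yl)lithium | COc1cc([Li])oc1CCCCCCCCCCCCCCCCCCCCCCC | intermediate (not isolated)
10 | methyl 4-methoxy-5-tricosylfuran-2-carboxylate | COC(=O)c1cc(OC)c(CCCCCCCCCCCCCCCCCCCCCCC)o1 | intermediate
11 | methyl (3E)-4-methoxy-2,5-dioxooctacos-3-enoate | COC(=O)C(=O)/C=C(/OC)C(=O)CCCCCCCCCCCCCCCCCCCCCCC | intermediate
12 | potassium 2-docosyl-4-methoxy-3,6-dioxocyclohexa-1,4-dien-1-olate | CCCCCCCCCCCCCCCCCCCCCCC1=C([O-])C(=O)C=C(OC)C1=O.[K+] | intermediate (not isolated)
13 | 3-docosyl-2-hydroxy-5-methoxycyclohexa-2,5-diene-1,4-dione | CCCCCCCCCCCCCCCCCCCCCCC1=C(O)C(=O)C=C(OC)C1=O | target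

Total step count: 6. Longest linear sequence: 6 steps (from tetracosanoic acid).

**Steps most likely to fail**

Step 6. The enolate may be diverted into 5-exo aldol addition at the C2 ketone, or the base may attack the push–pull enol ether, so that closure at the ester is outrun. The fallback replaces the ester by an aldehyde and the Claisen by an aldol closure of the same bond. It sets out from 7: lithiation as in step 4 and a DMF quench should give 4-methoxy-5-tricosylfuran-2-carbaldehyde F1. Sensitised photo-oxygenation (O2, hν, methylene blue, CH2Cl2, −78 °C) with Me2S reduction should open it to (3E)-4-methoxy-2,5-dioxooctacos-3-enal F2. The aldehyde is then by far the most electrophilic carbonyl, so Et3N should induce 6-exo aldol closure, and the aldol tautomerises to 3-docosyl-5-methoxybenzene-1,2,4-triol F3. Oxidation with air or FeCl3 brings the sequence back to the route at 13.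

Step 5. Epoxidation of the ester-deactivated furan may be slow, so that over-oxidation of the enedione or its hydration during isolation competes. The fallback uses a [4+2] cycloaddition instead of epoxidation. It sets out from 10: singlet oxygen (O2, hν, tetraphenylporphyrin, CH2Cl2, −78 °C) should add across C2/C5 to give methyl 5-methoxy-4-tricosyl-2,3,7-trioxabicyclo[2.2.1]hept-5-ene-1-carboxylate F4 (racemic). Reduction in the cold with Me2S comes back to the route at 11.

Step 3. The electrophilic 1-methoxyallenyl ketone may oligomerise, or add to the electron-rich furan as it forms, faster than it cyclises. The fallback cyclises at the alcohol oxidation level and replaces steps 2 and 3. It sets out from 3: LiAlH4 reduction (THF, 0 °C) should give tetracosanal F5. Addition of 5 should give 3-methoxyheptacosa-1,2-dien-4-ol F6 (racemic). KOtBu in DMSO should effect 5-endo cyclisation to 3-methoxy-2-tricosyl-2,5-dihydrofuran F7 (racemic), whose stereocentre is destroyed when DDQ dehydrogenation comes back to the route at 7.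

**Further compounds**
F1 | step 6 | 4-methoxy-5-tricosylfuran-2-carbaldehyde | COc1cc(C=O)oc1CCCCCCCCCCCCCCCCCCCCCCC
F2 | step 6 | (3E)-4-methoxy-2,5-dioxooctacos-3-enal | O=CC(=O)/C=C(/OC)C(=O)CCCCCCCCCCCCCCCCCCCCCCC
F3 | step 6 | 3-docosyl-5-methoxybenzene-1,2,4-triol | COc1cc(O)c(O)c(CCCCCCCCCCCCCCCCCCCCCC)c1O
F4 | step 5 | methyl 5-methoxy-4-tricosyl-2,3,7-trioxabicyclo[2.2.1]hept-5-ene-1-carboxylate (racemic) | COC(=O)C12OOC(CCCCCCCCCCCCCCCCCCCCCCC)(O1)C(OC)=C2
F5 | step 3 | tetracosanal | CCCCCCCCCCCCCCCCCCCCCCCC=O
F6 | step 3 | 3-methoxyheptacosa-1,2-dien-4-ol (racemic) | C=C=C(OC)C(O)CCCCCCCCCCCCCCCCCCCCCCC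
F7 | step 3 | 3-methoxy-2-tricosyl-2,5-dihydrofuran (racemic) | COC1=CCOC1CCCCCCCCCCCCCCCCCCCCCCC
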